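**Retrosynthetic overview**
1. No ring is built: the only ring comes from 2-methoxy-5-methylphenol (1), oxidised to 2-methoxy-5-methyl-1,4-benzoquinone (2; numbering C1=O, C2–OMe, C3–H, C4=O, C5–Me, C6–H).
2. Chain: C25 = C22 + C3. 1-Bromodocosane (3) and 1,3-dibromopropane (4) give, via the Grignard reagent (5), 1-bromopentacosane (6) and then 1-nitropentacosane (7).
3. Key disconnection C6–C1′: both carbons are natively electrophilic (quinone CH and the C–Br carbon), so C1′ is used with reversed polarity as the nitronate (8), a traceless d1 alkyl-anion equivalent.
4. One flask: conjugate addition of 8 to 2 gives hydroquinone (9), nitrite loss gives o-quinone methide (10), and tautomerisation gives the target (11), redox-neutral and without protecting groups.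

Assumption: the target (C33H58O3, side chain read as n-pentacosyl) has no stereocentre and no stereogenic double bond, so there is no enantiomer to select; the ring numbering of 2 is kept for all later compounds.

**Step 1**
Reactants: 1 2-methoxy-5-methylphenol
Product: 2 2-methoxy-5-methyl-1,4-benzoquinone
Conditions: (KSO3)2NO (2.2 equiv), aq KH2PO4/acetone, 0 °C → rt
Reagents that add atoms: Fremy's salt (potassium nitrosodisulfonate), [K+].[K+].[O-]S(=O)(=O)N([O])S(=O)(=O)[O-]
Why: Teuber oxidation: the phenoxyl radical is trapped by a second nitroxide at the free para position (C4) and loss of imidodisulfonate gives the p-quinone, the usual outcome for guaiacols with an open para site.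

**Step 2**
Reactants: 3 1-bromodocosane; 4 1,3-dibromopropane
Product: 6 1-bromopentacosane, via docosylmagnesium bromide 5 (not isolated)
Conditions: Mg, THF, 50 °C; then added to 4 (5 equiv), Li2CuCl4 (3 mol %), THF, 0 °C → rt
Reagents that add atoms: none
Why: Kochi copper-catalysed sp3–sp3 cross-coupling of a primary alkyl Grignard reagent with a primary alkyl bromide, where the five-fold excess of 4 and inverse addition suppress coupling at the second C–Br bond.

**Step 3**
Reactants: 6 1-bromopentacosane
Product: 7 1-nitropentacosane
Conditions: AgNO2 (1.5 equiv), Et2O/toluene, 0 °C → rt, dark, 48 h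
Reagents that add atoms: silver nitrite, [Ag+].[O-]N=O
Why: Victor Meyer reaction: silver-assisted SN2 displacement of a primary bromide by ambident nitrite gives mainly the N-alkylated nitroalkane, and the minor alkyl nitrite is removed on recrystallisation.

**Step 4**
Reactants: 7 1-nitropentacosane; 2 2-methoxy-5-methyl-1,4-benzoquinone
Product: 11 2-methoxy-5-methyl-6-pentacosyl-1,4-benzoquinone, via potassium nitronate 8 (not isolated), via nitroalkyl hydroquinone 9 (not isolated), via o-quinone methide 10 (not isolated)
Conditions: KOtBu (1.0 equiv), THF, 0 °C; then added slowly to 2 (1.3 equiv), THF/DMF 4:1, −20 °C → rt, Ar; AcOH quench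
Reagents that add atoms: none
Why: Proposed new method: the soft nitronate 8 should add in Michael fashion to C6 of 2 (C3 is the electron-rich β-carbon of the enol ether, and addition at C5 is reversible because that adduct cannot aromatise), enolisation gives hydroquinone 9 (racemic at C1′, a stereocentre that is then erased), its ortho-phenoxide expels nitrite by E1cB to give o-quinone methide 10, and 10 tautomerises to the more stable quinone 11, so the C–H alkylation is redox-neutral and needs no separate denitration or re-oxidation; the closest known reaction types are the nitro-Michael addition followed by base-induced loss of HNO2 from β-nitro ketones and the base-mediated generation of o-quinone methides from o-hydroxybenzyl sulfones.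

**Compound list**
1 | 2-methoxy-5-methylphenol | COc1ccc(C)cc1O | starting material
2 | 2-methoxy-5-methyl-1,4-benzoquinone (2-methoxy-5-methylcyclohexa-2,5-diene-1,4-dione) | COC1=CC(=O)C(C)=CC1=O | intermediate
3 | 1-bromodocosane | CCCCCCCCCCCCCCCCCCCCCCBr | starting material
4 | 1,3-dibromopropane | BrCCCBr | starting material
5 | docosylmagnesium bromide | CCCCCCCCCCCCCCCCCCCCCC[Mg]Br | intermediate
6 | 1-bromopentacosane | CCCCCCCCCCCCCCCCCCCCCCCCCBr | intermediate
7 | 1-nitropentacosane | CCCCCCCCCCCCCCCCCCCCCCCCC[N+](=O)[O-] | intermediate
8 | potassium pentacosane-1-nitronate | CCCCCCCCCCCCCCCCCCCCCCCCC=[N+]([O-])[O-].[K+] | intermediate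
9 | 2-methoxy-5-methyl-6-(1-nitropentacosyl)benzene-1,4-diol, racemic at C1′, present in the flask as its mono-potassium salt | CCCCCCCCCCCCCCCCCCCCCCCCC(c1c(C)c(O)cc(OC)c1O)[N+](=O)[O-] | intermediate
10 | 4-hydroxy-2-methoxy-5-methyl-6-pentacosylidenecyclohexa-2,4-dien-1-one, exocyclic alkene geometry not defined | CCCCCCCCCCCCCCCCCCCCCCCCC=C1C(C)=C(O)C=C(OC)C1=O | intermediate
11 | 2-methoxy-5-methyl-6-pentacosyl-1,4-benzoquinone (5-methoxy-2-methyl-3-pentacosylcyclohexa-2,5-diene-1,4-dione), achiral | CCCCCCCCCCCCCCCCCCCCCCCCCC1=C(C)C(=O)C=C(OC)C1=O | target

**Totals**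
Total step count: 4. Longest linear sequence: 3 steps (3 → 6 → 7 → 11); step 1 is a one-step side branch.

**Three steps most likely to fail**

Step 4 (key step). The risks are electron transfer from 8 to 2 instead of C–C bond formation, ipso attack at C2 with loss of methoxide, attack at C3, and capture of 10 by a second nitronate. The fallback sets out from phenol 1 and bromide 6 and comes back at target 11. Phenol 1 is protected as the MOM ether 1-methoxy-2-(methoxymethoxy)-4-methylbenzene F1 (MOMCl, iPr2NEt, CH2Cl2). Directed ortho-lithiation (n-BuLi, TMEDA, THF, 0 °C) takes place at the only position ortho to the OMOM group, and the aryllithium is alkylated with 6 (THF/DMPU, −78 °C → rt) to give 1-methoxy-2-(methoxymethoxy)-4-methyl-3-pentacosylbenzene F2. HCl in MeOH/THF then frees 6-methoxy-3-methyl-2-pentacosylphenol F3, and Fremy's salt under the conditions of step 1 oxidises the free para position to give 11. This places the chain by the substitution pattern of the phenol, not by the electronic bias of the quinone.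

Step 3. The risks are O-alkylation to pentacosyl nitrite and slow reaction of the poorly soluble C25 bromide. The fallback sets out from 6 and comes back at 7. Displacement with NaN3 (DMF/THF, 70 °C) gives 1-azidopentacosane F4, hydrogenation (H2, Pd/C, THF/EtOH) gives pentacosan-1-amine F5, and oxidation of the primary amine with dimethyldioxirane (acetone, rt) gives 7.

Step 2. The risks are double coupling of 4 to the C47 alkane and Wurtz homocoupling during Grignard formation. The fallback sets out from Grignard reagent 5 (made from 3 as in step 2) and comes back at 6. Allylation of 5 with allyl bromide (THF, 0 °C → rt), which needs no statistical control, gives pentacos-1-ene F6, and radical anti-Markovnikov addition of HBr (HBr, dibenzoyl peroxide, hexane, hν) gives 6.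

**Further compounds**
F1 | step 4 | 1-methoxy-2-(methoxymethoxy)-4-methylbenzene | COCOc1cc(C)ccc1OC
F2 | step 4 | 1-methoxy-2-(methoxymethoxy)-4-methyl-3-pentacosylbenzene | CCCCCCCCCCCCCCCCCCCCCCCCCc1c(C)ccc(OC)c1OCOC
F3 | step 4 | 6-methoxy-3-methyl-2-pentacosylphenol | CCCCCCCCCCCCCCCCCCCCCCCCCc1c(C)ccc(OC)c1O
F4 | step 3 | 1-azidopentacosane | CCCCCCCCCCCCCCCCCCCCCCCCCN=[N+]=[N-]
F5 | step 3 | pentacosan-1-amine | CCCCCCCCCCCCCCCCCCCCCCCCCN
F6 | step 2 | pentacos-1-ene | C=CCCCCCCCCCCCCCCCCCCCCCCC
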